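Which of these flasks ends with the most product, and how much product does each one hold?

| setting | teal | violet | grey | amber |
|---|---|---|---|---|
| substrate | 0.010 M | 0.010 M | 0.010 M | 0.010 M |
| partner | 1.80 equiv | 1.80 equiv | 1.80 equiv | 1.80 equiv |
| free catalyst | 0.1 mol% | 0.1 mol% | 0.1 mol% | 0.1 mol% |
| temperature | 130 °C | 85 °C | 115 °C | 100 °C |
| time | 15 min | 15 min | 15 min | 15 min |

    free catalyst + product ⇌ idle complex, settled at all times (K1 = 34 M⁻¹, ΔH1 = −47.0 kJ mol⁻¹)
    catalyst intermediate C → spent catalyst (k2 = 0.78 min⁻¹, Ea2 = 112 kJ mol⁻¹)
    catalyst intermediate C → free catalyst + product (k3 = 7300 min⁻¹, Ea3 = 80.0 kJ mol⁻¹)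
    catalyst intermediate B → catalyst intermediate C (k4 = 300 min⁻¹, Ea4 = 70.0 kJ mol⁻¹)
    partner + catalyst intermediate A → catalyst intermediate B (k5 = 3500 M⁻¹ min⁻¹, Ea5 = 63.0 kJ mol⁻¹)
    substrate + free catalyst ⇌ catalyst intermediate A (K6 = 88 M⁻¹, k6 = 15000 M⁻¹ min⁻¹, Ea6 = 47.0 kJ mol⁻¹, ΔH6 = −40.0 kJ mol⁻¹)
    (constants at 100 °C)

- for product the idle complex is counted in
- the list of constants is for 100 °C, to be carried to other temperatures by the activation energies and enthalpies

- the best flask by amount of product, in percent of the substrate charged; "all alike" if 1.5 percentage points covers them all (teal / violet / grey / amber / all alike)
- amount of product at the end, in percent of the substrate charged, teal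
- amount of product at the end, in percent of the substrate charged, violet
- amount of product at the end, in percent of the substrate charged, grey
- amount of product at the end, in percent of the substrate charged, amber

A loading of 0.1 mol% means that each catalyst must turn over 1000 times on average to convert the whole charge, so I first ask whether it lives that long. Catalyst intermediate C has two exits, to product and to spent catalyst. Both rates carry the same c(catalyst intermediate C), so their ratio is simply the ratio of the two constants, whatever that concentration does. In teal this ratio is 4340, and I carry it as the turnover ceiling: the product made per catalyst spent, the usual turnover number of a dying catalyst.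

The loss has the higher activation energy, 112 kJ mol⁻¹ against 80.0 kJ mol⁻¹, so the ceiling is lower in teal than the 14400 of violet. But even in teal the ceiling is higher than the turnovers needed, and converting the whole charge there spends 23.0% of the catalyst. So the end state I expect in teal is full conversion with 77.0% of the catalyst not spent.

That tells me where teal is heading, but not how far it gets in 15 min. From violet to teal, step 5 speeds up by a factor of 11 and step 4 by 14. The loss speeds up by 67, which is more, but the ceiling in teal is still higher than the turnovers needed. I commit to teal as the best flask and to product rising with temperature. My reckoning stops there and gives no percentages.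

The forecast names teal and gives 52.5% for teal, 41% for grey, 27.5% for amber and 16% for violet, on the ground that “deactivation and the weak product inhibition cost only a little and the hottest flask still wins”.

The simulation puts teal first, with 52.7% in teal, 40.8% in grey, 27.8% in amber and 16.2% in violet.

In teal, the ceiling turns 52.7% of product into 12.1% of the catalyst spent, and the flask reads 12.1% at 15.0 min, with 47% of the substrate still there. Left until 150 min, teal reaches 99.2% with 22.8% spent. The neighbouring flask is teal with 1.10 equiv of partner, at the same temperature and so under the same ceiling, and it makes 37.8% by 15.0 min. The ceiling turns that into 8.70% of the catalyst spent, and that flask reads 8.70%.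

The numbers of this flask stand for no real mixture; the run is a simulation.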